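After 50.0 min, Thursday's run had lost 0.196 mM min⁻¹ of solid L on average and Wednesday's 0.202 mM min⁻¹, and that was where I began when you asked for a quick number on the new flask and offered your hunch that the solid was holding things back.

in all of them: Q 2 mol%
- Thursday's: L 28 mM; X 1.5 equiv; run made earlier
- Wednesday's: L 44 mM; X 1.5 equiv; run made earlier
- flask: L 20 mM; X 1.50 equiv

| run | time / min | D / % | L / % |
|---|---|---|---|
| Thursday's | 4.00 | 1 | 97 |
| Thursday's | 12.0 | 4 | 92 |
| Thursday's | 25.0 | 8 | 82 |
| Thursday's | 40.0 | 17 | 76 |
| Thursday's | 50.0 | 21 | 65 |
| Wednesday's | 10.0 | 0 | 98 |
| Wednesday's | 20.0 | 4 | 90 |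
| Wednesday's | 30.0 | 8 | 87 |
| Wednesday's | 40.0 | 11 | 80 |
| Wednesday's | 50.0 | 20 | 77 |

(readings scatter by 1.5 percentage points)

* factor on the rate of making D when 50 % of the L are converted (what has only dissolved counts as not reacted) if X is charged twice over
* factor on the rate when 50 % of the L are converted (what has only dissolved counts as not reacted) if Q is charged at 0.4 mol% instead

- L is a solid; its amount is given per volume of the solution
- the analysis behind the earlier runs scatters by 1.5 percentage points, standard deviation
- at the start none of L is in solution
- what has only dissolved of L counts as not reacted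
- what has left E counts as converted, also if it is not yet product

The two readings agreed although Wednesday's charge was 1.57 times Thursday's, so I treated the loss as zero-order and took their mean as the supply rate, the amount of L leaving the solid per minute, 0.199 mM min⁻¹. At that rate I reckoned that the new flask would lose 50 % of its solid L in 50.2 min. Putting that time back in left 10.0 mM of solid in the reckoning, so in it the supply was still running at that time; what has only dissolved does not count as converted, so I took that time as the early end for the 50 % mark. The supply rate gives no factor itself, but it is a yardstick for the rate of making D.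

The forecast gave 1.1 (from 0.95 to 1.6) for doubled X and 0.45 (from 0.2 to 1) for less Q, reasoning that at this point “D formation is already about 90% of supply”.

The simulation gave 1.34 for doubled X and 0.264 for less Q.

    X + Z → Q + D (k = 23.2 M⁻¹ min⁻¹)
    L ⇌ E, rate k2*(cs2 - [E]) while solid is left; crystals form when [E] > cs2 (solubility = 1.80 mM, k = 0.120 min⁻¹)
    Q + J ⇌ Z (K = 460 M⁻¹, k = 233 M⁻¹ min⁻¹)
    E + Q → Q + J (k = 2030 M⁻¹ min⁻¹)

In the new flask, L left the solid at 0.178 mM min⁻¹ over the first 50.0 min, somewhat slower than the supply rate, and the 50 % mark came at 58.9 min, while Q turned E into J and 47.3 % of the catalyst stood as Z at 50.0 min. Between 25.0 min and 50.0 min, D grew by 0.106 mM min⁻¹, about half of the supply rate, with J reaching 21.5 %, and at 103 min the rate still stood at 0.97 of its value at the mark.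

The readings were generated by integration with made-up constants; noise was put on by code.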